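Ring A is built de novo: a Danheiser benzannulation joins 3-ethoxycyclobutenone to a siloxyalkyne that already holds the quaternary carbon of the 1,1-dimethylallyl group. In one thermal operation (vinylketene [2+2], 4π opening, 6π closure) the benzene ring forms with its three oxygens differentiated and the tert-alkyl group fixed on the future C8 of ring A, flanked by O7 and O1 (on C8a) and para to O5, so no C6 versus C8 prenylation problem arises. The free hydroxyl of the resulting resorcinol then directs formylation to the future C4a, a benzylic Grignard reagent brings ring B, and ring C closes by one-carbon insertion before deprotection.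

Key step: step 3

Remark: isoflavone numbering is used (O1, C2, C3, C4, C4a, C5 to C8, C8a; ring B positions primed); the target is achiral, so no configuration has to be set or preserved.

Step 1
Reactants: 1 ethyl 2,2-dimethylbut-3-enoate
Product: 4 triisopropyl[(3,3-dimethylpent-4-en-1-yn-1-yl)oxy]silane, via dibromomethyl ketone 2 (not isolated), via lithium ynolate 3 (not isolated)
Conditions: CH2Br2, LiTMP, THF, −78 °C; LiHMDS; n-BuLi, −78 to 25 °C; TIPSCl, −78 to 0 °C
Reagents that add atoms: dibromomethane BrCBr; triisopropylsilyl chloride CC(C)[Si](Cl)(C(C)C)C(C)C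
Why: Kowalski ester homologation, in which dibromomethyllithium adds to the ester, the enolate of dibromo ketone 2 undergoes bromine–lithium exchange and a carbenoid 1,2-shift of the tertiary group to ynolate 3, and the oxygen of 3 is capped by the bulky chlorosilane to give a stable triisopropylsilyl ynol ether.

Step 2
Reactants: 5 ethoxyacetylene; 6 acetyl chloride
Product: 8 3-ethoxycyclobut-2-en-1-one, via ketene 7 (not isolated)
Conditions: Et3N, Et2O, 0 to 25 °C, slow addition of 6 to excess 5
Reagents that add atoms: none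
Why: Dehydrochlorination of the acid chloride by the amine gives ketene in the flask, which the electron-rich ynol ether traps in a ketene–alkyne [2+2] cycloaddition with its oxygen-distal carbon bonding to the ketene carbonyl carbon, giving the vinylogous ester directly.

Step 3
Reactants: 4 triisopropyl[(3,3-dimethylpent-4-en-1-yn-1-yl)oxy]silane; 8 3-ethoxycyclobut-2-en-1-one
Product: 13 5-ethoxy-2-(2-methylbut-3-en-2-yl)-3-[(triisopropylsilyl)oxy]phenol, via vinylketene 9 (not isolated), via vinylcyclobutenone 10 (not isolated), via dienylketene 11 (not isolated), via cyclohexadienone 12 (not isolated)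
Conditions: 8 (1.5 equiv), PhMe, 110 °C, sealed tube
Reagents that add atoms: none
Why: Heating opens 8 by a reversible conrotatory 4π electrocyclic reaction to vinylketene 9, whose ketene carbon is attacked by the oxygen-distal, nucleophilic carbon of ynol ether 4 (the carbon bearing the quaternary group) while the ketene α-carbon bonds to the siloxy carbon, a ketene–alkyne [2+2] cycloaddition that closes the four-membered ring of 10. A second 4π opening turns 10 into dienylketene 11, and a thermal disrotatory 6π electrocyclization, in which the ketene carbon bonds to the former ring CH2 of 8, closes ring A as dienone 12, which enolizes to phenol 13. The closest known reaction is the Danheiser benzannulation of cyclobutenones with triisopropylsiloxyalkynes to monosilylated resorcinols; pairing a 3-alkoxycyclobutenone with a tert-alkyl-substituted ynol ether applies it to a new pair of partners. No stereocenter is created in 13: the sp3 ring carbon of 10 forms racemic and is erased on ring opening, and only the isomer of 11 with the ketene and ethoxyvinyl groups cis can cyclize, the other reverting to 10. The one selectivity needed is the orientation of the [2+2], and the polarization of the ynol ether secures it, so that the quaternary carbon ends between the free hydroxyl and the siloxy group and para to the ethoxy group, with all three oxygens differentiated. The ketene is unhindered at its reacting carbon, the alkyne has no propargylic hydrogen to divert it, and the isolated vinyl group is a spectator.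

Step 4
Reactants: 13 5-ethoxy-2-(2-methylbut-3-en-2-yl)-3-[(triisopropylsilyl)oxy]phenol
Product: 15 6-ethoxy-2-hydroxy-3-(2-methylbut-3-en-2-yl)-4-[(triisopropylsilyl)oxy]benzaldehyde, via salicyl alcohol 14 (not isolated)
Conditions: MgCl2, Et3N, (CH2O)n, MeCN, reflux; cold dilute HCl work-up
Reagents that add atoms: paraformaldehyde (as formaldehyde) C=O
Why: Magnesium-mediated ortho-formylation (Casnati–Skattebøl reaction), in which the magnesium phenoxide delivers formaldehyde to the only unsubstituted ortho carbon and the salicyl alcohol 14 is oxidised in place by hydride transfer to a second formaldehyde, leaving the para position, the silyl ether and the alkene untouched.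

Step 5
Reactants: 16 2,4-dihydroxybenzaldehyde
Product: 17 2,4-bis(methoxymethoxy)benzaldehyde
Conditions: MOMCl, i-Pr2NEt, CH2Cl2, 0 to 40 °C
Reagents that add atoms: chloromethyl methyl ether COCCl
Why: O-Alkylation of both phenols with the chloromethyl ether under amine base (warming drives the hydrogen-bonded 2-hydroxyl) installs acetals that resist and chelate the later benzylic organomagnesium reagent.

Step 6
Reactants: 17 2,4-bis(methoxymethoxy)benzaldehyde
Product: 18 [2,4-bis(methoxymethoxy)phenyl]methanol
Conditions: NaBH4, MeOH, 0 °C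
Reagents that add atoms: none
Why: Chemoselective hydride reduction of the aryl aldehyde by NaBH4, to which the acetal ethers are inert.

Step 7
Reactants: 18 [2,4-bis(methoxymethoxy)phenyl]methanol
Product: 19 1-(chloromethyl)-2,4-bis(methoxymethoxy)benzene
Conditions: MsCl, i-Pr2NEt, CH2Cl2, 0 °C; used at once
Reagents that add atoms: methanesulfonyl chloride CS(=O)(=O)Cl
Why: Mesylation under a hindered amine, the very labile electron-rich benzylic mesylate being displaced in the flask by the liberated chloride, gives the benzylic chloride without acid that would harm the acetals and without quaternising the base.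

Step 8
Reactants: 15 6-ethoxy-2-hydroxy-3-(2-methylbut-3-en-2-yl)-4-[(triisopropylsilyl)oxy]benzaldehyde; 19 1-(chloromethyl)-2,4-bis(methoxymethoxy)benzene
Product: 21 racemic 2-[2,4-bis(methoxymethoxy)phenyl]-1-[6-ethoxy-2-hydroxy-3-(2-methylbut-3-en-2-yl)-4-[(triisopropylsilyl)oxy]phenyl]ethan-1-ol, via benzylmagnesium chloride 20 (not isolated)
Conditions: 19 (3 equiv), Mg turnings, THF, 0 °C, slow dilute addition; then 15, −78 to 0 °C; aq NH4Cl
Reagents that add atoms: none
Why: Grignard addition of a benzylic organomagnesium reagent to an aryl aldehyde, the first equivalent being consumed by the phenol and the resulting magnesium phenoxide chelating the ortho formyl group, forms the carbinol stereocenter as a racemate, which is immaterial because the next step oxidises it.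

Step 9
Reactants: 21 racemic 2-[2,4-bis(methoxymethoxy)phenyl]-1-[6-ethoxy-2-hydroxy-3-(2-methylbut-3-en-2-yl)-4-[(triisopropylsilyl)oxy]phenyl]ethan-1-ol
Product: 22 2-[2,4-bis(methoxymethoxy)phenyl]-1-[6-ethoxy-2-hydroxy-3-(2-methylbut-3-en-2-yl)-4-[(triisopropylsilyl)oxy]phenyl]ethan-1-one
Conditions: activated MnO2 (excess), CH2Cl2, 25 °C, on crude 21
Reagents that add atoms: none
Why: Heterogeneous MnO2 oxidation is selective for benzylic alcohols and tolerates the free phenol, the silyl ether, the acetals and the terminal alkene, so it removes the only stereocenter and gives the hydrogen-bonded ortho-hydroxy ketone without exposing the dehydration-prone carbinol to acid.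

Step 10
Reactants: 22 2-[2,4-bis(methoxymethoxy)phenyl]-1-[6-ethoxy-2-hydroxy-3-(2-methylbut-3-en-2-yl)-4-[(triisopropylsilyl)oxy]phenyl]ethan-1-one
Product: 24 3-[2,4-bis(methoxymethoxy)phenyl]-5-ethoxy-8-(2-methylbut-3-en-2-yl)-7-[(triisopropylsilyl)oxy]-4H-chromen-4-one, via enaminone 23 (not isolated)
Conditions: DMF-DMA (3 equiv), PhMe, 90 °C
Reagents that add atoms: N,N-dimethylformamide dimethyl acetal COC(OC)N(C)C
Why: Isoflavone synthesis from a 2-hydroxydeoxybenzoin, in which the activated methylene condenses with the formamide acetal to enaminone 23 and the ortho phenol then attacks its β-carbon in a 6-endo addition–elimination that expels dimethylamine and closes ring C with the inserted carbon as C2.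

Step 11
Reactants: 24 3-[2,4-bis(methoxymethoxy)phenyl]-5-ethoxy-8-(2-methylbut-3-en-2-yl)-7-[(triisopropylsilyl)oxy]-4H-chromen-4-one
Product: 25 3-(2,4-dihydroxyphenyl)-5-hydroxy-8-(2-methylbut-3-en-2-yl)-7-[(triisopropylsilyl)oxy]-4H-chromen-4-one
Conditions: BCl3 (excess), CH2Cl2, −78 to 0 °C; then H2O
Reagents that add atoms: none
Why: Boron trichloride cleaves the two MOM acetals at low temperature and, on warming, the ethyl ether held in a six-membered chelate between O5 and the C4 carbonyl (chloride attack on the activated ethyl group), while the hindered aryl silyl ether on O7 is expected to persist and so blocks acid-induced ring closure of that oxygen onto the neighbouring vinyl group.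

Step 12
Reactants: 25 3-(2,4-dihydroxyphenyl)-5-hydroxy-8-(2-methylbut-3-en-2-yl)-7-[(triisopropylsilyl)oxy]-4H-chromen-4-one
Product: 26 3-(2,4-dihydroxyphenyl)-5,7-dihydroxy-8-(2-methylbut-3-en-2-yl)-4H-chromen-4-one
Conditions: TBAF, AcOH, THF, 0 to 25 °C
Reagents that add atoms: none
Why: Fluoride-induced cleavage of the aryl silyl ether, buffered with acetic acid so that the polyphenolic isoflavone is not exposed to strong base, releases the 7-hydroxyl and gives the target, which has no stereocenter.

Compound list
1 | ethyl 2,2-dimethylbut-3-enoate | C=CC(C)(C)C(=O)OCC | starting material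
2 | 1,1-dibromo-3,3-dimethylpent-4-en-2-one (present as its lithium enolate) | C=CC(C)(C)C(=O)C(Br)Br | intermediate
3 | lithium 3,3-dimethylpent-4-en-1-yn-1-olate | C=CC(C)(C)C#C[O-].[Li+] | intermediate
4 | triisopropyl[(3,3-dimethylpent-4-en-1-yn-1-yl)oxy]silane | C=CC(C)(C)C#CO[Si](C(C)C)(C(C)C)C(C)C | intermediate
5 | ethoxyacetylene | C#COCC | starting material
6 | acetyl chloride | CC(Cl)=O | starting material
7 | ketene | C=C=O | intermediate
8 | 3-ethoxycyclobut-2-en-1-one | CCOC1=CC(=O)C1 | intermediate
9 | 3-ethoxybuta-1,3-dien-1-one ((1-ethoxyvinyl)ketene) | C=C(OCC)C=C=O | intermediate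
10 | racemic 4-(1-ethoxyethenyl)-2-(2-methylbut-3-en-2-yl)-3-[(triisopropylsilyl)oxy]cyclobut-2-en-1-one | C=CC(C)(C)C1=C(O[Si](C(C)C)(C(C)C)C(C)C)C(C(=C)OCC)C1=O | intermediate
11 | (3E)-5-ethoxy-2-(2-methylbut-3-en-2-yl)-3-[(triisopropylsilyl)oxy]hexa-1,3,5-trien-1-one (ketene carbon and ethoxyvinyl group cis) | C=CC(C)(C)C(=C=O)/C(O[Si](C(C)C)(C(C)C)C(C)C)=C\C(=C)OCC | intermediate
12 | 5-ethoxy-2-(2-methylbut-3-en-2-yl)-3-[(triisopropylsilyl)oxy]cyclohexa-2,4-dien-1-one | C=CC(C)(C)C1=C(O[Si](C(C)C)(C(C)C)C(C)C)C=C(OCC)CC1=O | intermediate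
13 | 5-ethoxy-2-(2-methylbut-3-en-2-yl)-3-[(triisopropylsilyl)oxy]phenol | C=CC(C)(C)c1c(O)cc(OCC)cc1O[Si](C(C)C)(C(C)C)C(C)C | intermediate
14 | 3-ethoxy-2-(hydroxymethyl)-6-(2-methylbut-3-en-2-yl)-5-[(triisopropylsilyl)oxy]phenol | C=CC(C)(C)c1c(O)c(CO)c(OCC)cc1O[Si](C(C)C)(C(C)C)C(C)C | intermediate
15 | 6-ethoxy-2-hydroxy-3-(2-methylbut-3-en-2-yl)-4-[(triisopropylsilyl)oxy]benzaldehyde | C=CC(C)(C)c1c(O)c(C=O)c(OCC)cc1O[Si](C(C)C)(C(C)C)C(C)C | intermediate
16 | 2,4-dihydroxybenzaldehyde | O=Cc1ccc(O)cc1O | starting material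
17 | 2,4-bis(methoxymethoxy)benzaldehyde | COCOc1ccc(C=O)c(OCOC)c1 | intermediate
18 | [2,4-bis(methoxymethoxy)phenyl]methanol | COCOc1ccc(CO)c(OCOC)c1 | intermediate
19 | 1-(chloromethyl)-2,4-bis(methoxymethoxy)benzene | COCOc1ccc(CCl)c(OCOC)c1 | intermediate
20 | [2,4-bis(methoxymethoxy)benzyl]magnesium chloride | COCOc1ccc(C[Mg]Cl)c(OCOC)c1 | intermediate
21 | racemic 2-[2,4-bis(methoxymethoxy)phenyl]-1-[6-ethoxy-2-hydroxy-3-(2-methylbut-3-en-2-yl)-4-[(triisopropylsilyl)oxy]phenyl]ethan-1-ol | C=CC(C)(C)c1c(O)c(C(O)Cc2ccc(OCOC)cc2OCOC)c(OCC)cc1O[Si](C(C)C)(C(C)C)C(C)C | intermediate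
22 | 2-[2,4-bis(methoxymethoxy)phenyl]-1-[6-ethoxy-2-hydroxy-3-(2-methylbut-3-en-2-yl)-4-[(triisopropylsilyl)oxy]phenyl]ethan-1-one | C=CC(C)(C)c1c(O)c(C(=O)Cc2ccc(OCOC)cc2OCOC)c(OCC)cc1O[Si](C(C)C)(C(C)C)C(C)C | intermediate
23 | 2-[2,4-bis(methoxymethoxy)phenyl]-3-(dimethylamino)-1-[6-ethoxy-2-hydroxy-3-(2-methylbut-3-en-2-yl)-4-[(triisopropylsilyl)oxy]phenyl]prop-2-en-1-one (alkene geometry not controlled, either isomer cyclizes) | C=CC(C)(C)c1c(O)c(C(=O)C(=CN(C)C)c2ccc(OCOC)cc2OCOC)c(OCC)cc1O[Si](C(C)C)(C(C)C)C(C)C | intermediate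
24 | 3-[2,4-bis(methoxymethoxy)phenyl]-5-ethoxy-8-(2-methylbut-3-en-2-yl)-7-[(triisopropylsilyl)oxy]-4H-chromen-4-one | C=CC(C)(C)c1c(O[Si](C(C)C)(C(C)C)C(C)C)cc(OCC)c2c(=O)c(-c3ccc(OCOC)cc3OCOC)coc12 | intermediate
25 | 3-(2,4-dihydroxyphenyl)-5-hydroxy-8-(2-methylbut-3-en-2-yl)-7-[(triisopropylsilyl)oxy]-4H-chromen-4-one | C=CC(C)(C)c1c(O[Si](C(C)C)(C(C)C)C(C)C)cc(O)c2c(=O)c(-c3ccc(O)cc3O)coc12 | intermediate
26 | 3-(2,4-dihydroxyphenyl)-5,7-dihydroxy-8-(2-methylbut-3-en-2-yl)-4H-chromen-4-one (CNP0275995.0) | C=CC(C)(C)c1c(O)cc(O)c2c(=O)c(-c3ccc(O)cc3O)coc12 | target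

Total step count: 12.
Longest linear sequence: 8 steps (steps 1, 3, 4, 8, 9, 10, 11, 12 from ester 1; the branches through step 2 and through steps 5 to 7 are equally long).

Steps most likely to fail

Step 3. The vinylogous-ester cyclobutenone may open too slowly, so that at the temperature it needs the siloxyalkyne isomerises by silyl shift or the vinylketene oligomerises before the hindered [2+2] takes place. The fallback generates the same vinylketene 9 at or below room temperature by 1,4-dehydrochlorination instead of electrocyclic opening; it sets out from siloxyalkyne 4 and returns at phenol 13. Commercial ethyl (E)-3-ethoxybut-2-enoate would be saponified (KOH, aqueous EtOH, then careful acidification at 0 °C) to (E)-3-ethoxybut-2-enoic acid F1, and oxalyl chloride with catalytic DMF would convert this to (E)-3-ethoxybut-2-enoyl chloride F2. Slow addition of F2 to 4 and Et3N in CH2Cl2 at 0 to 25 °C should give 9 by γ-deprotonation, the ketene–ynol ether [2+2] should then give 10, and brief warming (PhMe, 80 °C) should carry 10 through 11 and 12 to 13.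

Step 11. Slow cleavage of the chelated ethyl ether may force longer or warmer exposure to BCl3 and HCl, during which Markovnikov addition to the vinyl group, or loss of the silyl cap followed by ring closure of O7 onto the alkene, can intervene. The fallback separates the two cleavages and avoids boron halides; it sets out from 24 and returns at 25. Acid-catalysed methanolysis of the acetals (PPTS or dilute HCl, MeOH, 40 °C) would give 3-(2,4-dihydroxyphenyl)-5-ethoxy-8-(2-methylbut-3-en-2-yl)-7-[(triisopropylsilyl)oxy]-4H-chromen-4-one F3. The peri ethyl ether would then be cleaved under non-protic conditions with MgI2 (etherate, PhMe/THF, 60 to 80 °C), iodide attacking the ethyl group of the magnesium chelate between O5 and the C4 carbonyl, to give 25 after mild aqueous work-up.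

Step 8. Wurtz-type homocoupling may consume the electron-rich benzylic chloride while the Grignard reagent is formed, and addition may stall once the ortho hydroxyl of the hindered aldehyde has become a phenoxide. The fallback builds the isoflavone by C3–C1′ cross-coupling instead; it sets out from 15 and returns at 24.
- Ring A/C partner: MeMgBr (excess, THF) would give racemic 1-[6-ethoxy-2-hydroxy-3-(2-methylbut-3-en-2-yl)-4-[(triisopropylsilyl)oxy]phenyl]ethan-1-ol F4. MnO2 would give 1-[6-ethoxy-2-hydroxy-3-(2-methylbut-3-en-2-yl)-4-[(triisopropylsilyl)oxy]phenyl]ethan-1-one F5. DMF-DMA (PhMe, 90 °C) would give (E)-3-(dimethylamino)-1-[6-ethoxy-2-hydroxy-3-(2-methylbut-3-en-2-yl)-4-[(triisopropylsilyl)oxy]phenyl]prop-2-en-1-one F6. I2 (1.05 equiv, CHCl3, 0 to 25 °C) would close ring C to 5-ethoxy-3-iodo-8-(2-methylbut-3-en-2-yl)-7-[(triisopropylsilyl)oxy]-4H-chromen-4-one F7, the enaminone being far more reactive toward iodine than the isolated vinyl group.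
- Ring B partner: commercial 4-bromoresorcinol would be converted (MOMCl, i-Pr2NEt) into 1-bromo-2,4-bis(methoxymethoxy)benzene F8 and then (n-BuLi, THF, −78 °C; B(OMe)3; aqueous work-up) into [2,4-bis(methoxymethoxy)phenyl]boronic acid F9.
- Coupling: Suzuki–Miyaura coupling of F7 with F9 (Pd(PPh3)4, K2CO3, dioxane/H2O, 80 °C) should give 24.

Further compounds
F1 | step 3 | (E)-3-ethoxybut-2-enoic acid | CCO/C(C)=C/C(=O)O
F2 | step 3 | (E)-3-ethoxybut-2-enoyl chloride | CCO/C(C)=C/C(=O)Cl
F3 | step 11 | 3-(2,4-dihydroxyphenyl)-5-ethoxy-8-(2-methylbut-3-en-2-yl)-7-[(triisopropylsilyl)oxy]-4H-chromen-4-one | C=CC(C)(C)c1c(O[Si](C(C)C)(C(C)C)C(C)C)cc(OCC)c2c(=O)c(-c3ccc(O)cc3O)coc12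
F4 | step 8 | racemic 1-[6-ethoxy-2-hydroxy-3-(2-methylbut-3-en-2-yl)-4-[(triisopropylsilyl)oxy]phenyl]ethan-1-ol | C=CC(C)(C)c1c(O)c(C(C)O)c(OCC)cc1O[Si](C(C)C)(C(C)C)C(C)C
F5 | step 8 | 1-[6-ethoxy-2-hydroxy-3-(2-methylbut-3-en-2-yl)-4-[(triisopropylsilyl)oxy]phenyl]ethan-1-one | C=CC(C)(C)c1c(O)c(C(C)=O)c(OCC)cc1O[Si](C(C)C)(C(C)C)C(C)C
F6 | step 8 | (E)-3-(dimethylamino)-1-[6-ethoxy-2-hydroxy-3-(2-methylbut-3-en-2-yl)-4-[(triisopropylsilyl)oxy]phenyl]prop-2-en-1-one | C=CC(C)(C)c1c(O)c(C(=O)/C=C/N(C)C)c(OCC)cc1O[Si](C(C)C)(C(C)C)C(C)C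
F7 | step 8 | 5-ethoxy-3-iodo-8-(2-methylbut-3-en-2-yl)-7-[(triisopropylsilyl)oxy]-4H-chromen-4-one | C=CC(C)(C)c1c(O[Si](C(C)C)(C(C)C)C(C)C)cc(OCC)c2c(=O)c(I)coc12
F8 | step 8 | 1-bromo-2,4-bis(methoxymethoxy)benzene | COCOc1ccc(Br)c(OCOC)c1
F9 | step 8 | [2,4-bis(methoxymethoxy)phenyl]boronic acid | COCOc1ccc(B(O)O)c(OCOC)c1
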